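Readings and results are calculated for an exercise, noise included.

The left-handed product and right-handed product together cannot outgrow the solid reagent charged: each takes up one coupling partner, and coupling partner comes from that solid. The next flask is planned with 0.0120 M of solid reagent for 30 min, and the decision is whether to keep that charge or raise it.

all flasks: left-handed substrate 0.010 M; right-handed substrate 0.010 M

| flask | solid reagent | remark | time |
|---|---|---|---|
| winter | 0.017 M | run made earlier |  |
| noon | 0.026 M | run made earlier |  |
| flask | 0.0120 M |  | 30 min |

- winter (time / min: left-handed product / %, left-handed substrate / %): 8.00: 7, 44; 10.0: 8, 34; 15.0: 17, 28; 20.0: 17, 28; 25.0: 26, 19; 40.0: 34, 8
- noon (time / min: left-handed product / %, left-handed substrate / %): 8.00: 8, 39; 10.0: 8, 33; 15.0: 12, 29; 20.0: 18, 27; 25.0: 19, 21; 40.0: 35, 6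

(each reading ± 2 percentage points)

* when, up to 30 min, the flask holds most left-handed product
* the amount of left-handed product, in percent of the left-handed substrate and right-handed substrate together charged, at that time

- coupling partner is single-handed; left-handed substrate and right-handed substrate are mirror images of each other, charged as a racemate, each of them at the stated concentration
- solid, in amounts per volume of the solution: solid reagent
- the numbers in the tables scatter by 2 percentage points (one standard deviation)
- steps under discussion: solid reagent <-> coupling partner; coupling partner + left-handed substrate -> left-handed product; coupling partner + right-handed substrate -> right-handed product; left-handed product <-> right-handed product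
- at the start none of the solid reagent is in solution
- the handed part of coupling partner does not stay in what it makes, so the products of the two hands are mirror images too

At 40.0 min the winter run reads 34 % of left-handed product and the noon run 35 %, though the noon run had 1.53 times the solid, so in these two runs the pace does not follow the solid charged. Left-handed substrate and left-handed product sum to 42.0 % in the winter run, below the half of the charge they started from, which reads as a leak into right-handed product. The reckoning here counts right-handed product equal to left-handed product, an assumption and not a reading. On that count the winter run has used about 68.0 % of the charge by then, less than the 85.0 % it was charged with as solid, so on this reckoning its readings describe a flask with solid present.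

The solid life, the time a solid charge lasts at the mean use read from the two runs up to 40.0 min, both products counted, is 34.8 min for the planned flask, whose solid is 60.0 % of the charge. That estimate is longer than 30 min by 4.80 min, a narrow margin for readings with this scatter, but the charge stays, and the reckoning puts the most left-handed product at 30 min, with 25.9 %.

The forecast gave 26 % at 30 min, saying of the solid that “it probably isn't exhausted”.

The flask holds most left-handed product at 30.0 min, 27.7 %, with 7.34 % of its own solid charge left at that time.

    solid reagent ⇌ coupling partner, rate k1*(cs1 - [coupling partner]) while solid is left; crystals form when [coupling partner] > cs1 (solubility = 0.960 mM, k = 0.00660 /s)
    coupling partner + left-handed substrate → left-handed product (k = 28.0 /M/s)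
    coupling partner + right-handed substrate → right-handed product (k = 12.0 /M/s)
    left-handed product ⇌ right-handed product (k = 0.0350 /s)

A neighbour flask with 0.0030 M of solid reagent, the other charges unchanged, is reckoned a solid life of 8.70 min, shorter than 30 min, and the solid is its limiting reagent, the first to run out; half of that solid as left-handed product is 7.50 %. At 30.0 min that neighbour holds 0 % of solid reagent and 7.50 % of left-handed product.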